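## Structural features

- The target is a C32H34O9 biscoumarin. Two identical 5,7-dimethoxycoumarin units are each bonded through C-8: coumarin A to the secondary carbinol carbon C-α, and coumarin B directly to C-2' of a 4',6',6'-trimethylcyclohex-3'-ene ring whose C-1' carries C-α.
- C-α (S), C-1' (S) and C-2' (R) are contiguous. The C-1' side chain and the C-2' aryl group are trans, and C-α/C-1' have the relationship of a syn aldol when C-2' is read as the carbonyl carbon.
- C-1' sits between the quaternary C-6' and the aryl-bearing C-2', and both aryl–C(sp3) bonds go to an arene position flanked by two oxygen substituents, so every bond around C-1' and C-2' is congested.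
- Fragile groups:
  - the two lactones (opened by hydroxide, attacked by organometallic reagents and strong hydrides);
  - the C-α–OH bond, benzylic to a trioxygenated ring and easily ionised by acid;
  - the doubly activated (allylic and benzylic) C-2'–H;
  - the trisubstituted alkene.
- The feature the key step exploits: the carbocycle with its three methyl groups and its double bond is, atom for atom, isophorone. C-2' is the carbonyl carbon, C-3'=C-4'(CH3) the enone double bond, C-6' the gem-dimethyl carbon and C-1' the α'-methylene carbon. C-2' is therefore one terminus of the allyl system C-2'/C-3'/C-4', and the C-8(coumarin B)–C-2' bond can be made by capture of that allyl cation by the intact, nucleophilic coumarin.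
- The real difficulty is not the ring. It is joining two hindered, base- and nucleophile-sensitive arenes to adjacent ring carbons with trans geometry and defined absolute configuration, without ionising C-α.

## Logic of the disconnections

**15 ⇒ 14.** The O–acetyl bond at C-α is cut. The free alcohol is a donor-substituted benzylic alcohol that cannot coexist with a carbocation elsewhere in the molecule, so it is carried as an ester. Nothing is simplified structurally. The forward step must remove a hindered acetate without opening the lactones for good and without touching C-2'–H.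

**14 ⇒ 11 + 1 (key).** The bond between C-8 of coumarin B and C-2' is cut.
- Reason: C-2' is allylic to C-3'=C-4', so this is the one bond that an electrophile-on-arene union can make with the coumarin intact and unmetalated.
- Gain: the whole coumarin B unit becomes commercial 1, the other fragment keeps only two stereocentres, and no ring has to be built.
- Demand: ionisation at C-2' and not at C-α, attack at the secondary terminus C-2' and at C-8 of 1, and entry of the arene anti to the C-1' substituent.
- In one sentence: 1 is alkylated at C-8 by the allyl cation released from 11.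

**11 ⇒ 10 ⇒ 9.** The C-2'–O(imidate) bond and then the C-2'–H bond are cut, which returns C-2' to a ketone. The reason is that the allyl cation precursor is then an enone and the ring is recognisable as isophorone. The forward steps need a 1,2-selective reduction in the presence of two esters and a leaving group that ionises at low temperature.

**9 ⇒ 8.** The O–acetyl bond at C-α is cut, revealing a β-hydroxy ketone. The forward acylation must not trigger β-elimination.

**8 ⇒ 3 + 6.** The C-α–C-1' bond is cut as an aldol bond. It lies between the carbinol carbon and the α'-carbon of the enone, and the cut separates coumarin A (as its 8-aldehyde) from the carbocycle. Both stereocentres of 8 arise here, so the forward step must be syn-selective and enantioselective on a hindered, electron-rich aldehyde.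

**6 ⇒ 4 and 3 ⇒ 1.** The O–Si bond of 6 and the C-8–CHO bond of 3 are cut, leading to commercial 4 and 1. The demands are kinetic α'-enolisation of 4 and C-8 selectivity in the formylation of 1.

## Other disconnections considered

**Alternative 1:** The first route that comes to mind cuts C-1'–C-2' and C-5'–C-6' in a Diels–Alder sense. Diene A1 and enone A2 would give ketone A3, which a hydride would reduce to 15.
- A2 is a β,β-dimethyl enone whose aroyl group is twisted out of conjugation, so it is a poor dienophile.
- The trans C-1'/C-2' relationship needs the exo arrangement of the aroyl group.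
- A2 offers no two-point binding site for a chiral Lewis acid, so absolute control is not in sight.
- C-α would be set last by substrate control alone, and A1 and A2 each have to be made from 1.
- The chosen plan buys the ring and sets C-α and C-1' together under catalyst control.

**Alternative 2:** The C-1'–C-2' bond is cut as a ring-contracting Claisen rearrangement of the 2-alkenyl-dihydropyran A4, a cyclic enol ether of the aryl ketone.
- The two-carbon tether C-5'/C-6' forces a boat transition state. With the accessible (E)-alkene this gives the cis ketone A5, the C-1' epimer of A3.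
- Epimerisation of A5 to A3 is not clearly downhill, because an axial aroyl group escapes one gauche contact with the gem-dimethyl group.
- The tertiary allylic ether stereocentre of A4 is hard to make in one enantiomeric form and ionises easily.

**Alternative 3:** The C-1'–C-2' bond is cut as an acyclic Ireland–Claisen rearrangement of the allylic ester A6 to the acid A7. The C-3'=C-4' bond is then closed by ring-closing metathesis with a second-generation Grubbs catalyst.
- The chair transition state would give the correct trans relationship, with chirality transferred from a secondary carbinol.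
- The tert-alkyl group must sit pseudo-axial in that chair, and a strong base is needed in the presence of a coumarin.
- Coumarin A must still be joined to a neopentyl-type carboxyl carbon and C-α set by ketone reduction.
- The route would be about eleven steps against eight.

Key step: step 7

Assumption: electrophilic substitution of 5,7-dimethoxycoumarin (formylation in step 1, allylation in step 7) takes place at C-8, the position para to the 5-methoxy group and flanked by only one methoxy group.

## Route

Step 1
Reactants: 1 5,7-dimethoxy-2H-chromen-2-one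
Product: 3 5,7-dimethoxy-2-oxo-2H-chromene-8-carbaldehyde, via chloro(methoxy)methyl arene 2 (not isolated)
Conditions: Cl2CHOMe, TiCl4, CH2Cl2, 0 °C to rt; then H2O
Reagents that add atoms: dichloromethyl methyl ether, COC(Cl)Cl; water, O
Why: Rieche formylation: the TiCl4-activated chloro ether attacks C-8 and the α-chloro ether 2 is hydrolysed on quenching. The lactone and the methyl ethers should tolerate TiCl4 at 0 °C.

Step 2
Reactants: 4 3,5,5-trimethylcyclohex-2-en-1-one (isophorone)
Product: 6 trimethyl[(3,3,5-trimethylcyclohexa-1,5-dien-1-yl)oxy]silane, via lithium dienolate 5 (not isolated)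
Conditions: LiN(iPr)2 (commercial solution), THF, −78 °C; Me3SiCl, −78 °C to 0 °C
Reagents that add atoms: chlorotrimethylsilane, C[Si](C)(C)Cl
Why: Kinetic deprotonation of the α'-methylene group by the hindered amide base gives the cross-conjugated dienolate 5, which is silylated on oxygen. No stereocentre is formed.

Step 3
Reactants: 3 5,7-dimethoxy-2-oxo-2H-chromene-8-carbaldehyde; 6 trimethyl[(3,3,5-trimethylcyclohexa-1,5-dien-1-yl)oxy]silane
Product: 8 8-[(S)-hydroxy[(1S)-4,6,6-trimethyl-2-oxocyclohex-3-en-1-yl]methyl]-5,7-dimethoxy-2H-chromen-2-one, via trimethylsilyl ether 7 (not isolated)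
Conditions: 2-butyl-4-(1H-indol-3-ylmethyl)-3-(4-methylbenzenesulfonyl)-1,3,2-oxazaborolidin-5-one (20 mol %, enantiomer giving (S,S)-8), EtCN, −78 °C; then 1 M HCl, THF, 0 °C
Reagents that add atoms: none
Why: Catalytic enantioselective Mukaiyama aldol addition through an open transition state: attack on the Si face of the boron-bound aldehyde fixes C-α as S (the catalyst enantiomer that gives this sense on this aldehyde is chosen by trial), and the CMe2 arm of the enol silane avoids the aryl group, which gives the syn (S,S) relationship at C-1'. Silyl transfer gives 7, which dilute acid cleaves on work-up.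

Step 4
Reactants: 8 8-[(S)-hydroxy[(1S)-4,6,6-trimethyl-2-oxocyclohex-3-en-1-yl]methyl]-5,7-dimethoxy-2H-chromen-2-one
Product: 9 (S)-(5,7-dimethoxy-2-oxo-2H-chromen-8-yl)[(1S)-4,6,6-trimethyl-2-oxocyclohex-3-en-1-yl]methyl acetate
Conditions: Ac2O, pyridine, 4-(dimethylamino)pyridine (10 mol %), CH2Cl2, 0 °C
Reagents that add atoms: acetic anhydride, CC(=O)OC(C)=O
Why: Nucleophile-catalysed acylation of the secondary alcohol at 0 °C, cold enough to avoid β-elimination of the β-acyloxy ketone. The acetyl group removes the donor character of the C-α oxygen for step 7, and no stereocentre is touched.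

Step 5
Reactants: 9 (S)-(5,7-dimethoxy-2-oxo-2H-chromen-8-yl)[(1S)-4,6,6-trimethyl-2-oxocyclohex-3-en-1-yl]methyl acetate
Product: 10 (S)-(5,7-dimethoxy-2-oxo-2H-chromen-8-yl)[(1R,2S)-2-hydroxy-4,6,6-trimethylcyclohex-3-en-1-yl]methyl acetate
Conditions: NaBH4, CeCl3·7H2O, MeOH–THF, −78 °C to −40 °C
Reagents that add atoms: none
Why: Luche reduction: 1,2-hydride addition to the enone should leave the lactone, the acetate and the C=C bonds alone. Hydride should enter anti to the axial C-6' methyl group and give mainly the cis alcohol shown; the C-2' configuration is of no consequence because this centre is ionised in step 7.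

Step 6
Reactants: 10 (S)-(5,7-dimethoxy-2-oxo-2H-chromen-8-yl)[(1R,2S)-2-hydroxy-4,6,6-trimethylcyclohex-3-en-1-yl]methyl acetate
Product: 11 (S)-(5,7-dimethoxy-2-oxo-2H-chromen-8-yl)[(1R,2S)-4,6,6-trimethyl-2-[(2,2,2-trichloroethanimidoyl)oxy]cyclohex-3-en-1-yl]methyl acetate
Conditions: Cl3CCN, 1,8-diazabicyclo[5.4.0]undec-7-ene (10 mol %), CH2Cl2, 0 °C
Reagents that add atoms: trichloroacetonitrile, ClC(Cl)(Cl)C#N
Why: Base-catalysed addition of the allylic alcohol to trichloroacetonitrile gives the trichloroacetimidate, a leaving group that can be ionised at −78 °C. Brief exposure to catalytic base at 0 °C should not allow a 1,3-acetyl shift.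

Step 7
Reactants: 11 (S)-(5,7-dimethoxy-2-oxo-2H-chromen-8-yl)[(1R,2S)-4,6,6-trimethyl-2-[(2,2,2-trichloroethanimidoyl)oxy]cyclohex-3-en-1-yl]methyl acetate; 1 5,7-dimethoxy-2H-chromen-2-one
Product: 14 (S)-(5,7-dimethoxy-2-oxo-2H-chromen-8-yl)[(1S,2R)-2-(5,7-dimethoxy-2-oxo-2H-chromen-8-yl)-4,6,6-trimethylcyclohex-3-en-1-yl]methyl acetate, via allyl cation 12 (not isolated), via dioxanylium ion 13 (not isolated)
Conditions: 1 (3 equiv), trimethylsilyl trifluoromethanesulfonate (Me3SiOTf, 20 mol %), 4 Å molecular sieves, CH2Cl2, −78 °C to −40 °C; Et3N quench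
Reagents that add atoms: none
Why: Me3SiOTf activates the imidate nitrogen and the C-2'–O bond ionises to the allyl cation 12 (C-2'/C-3'/C-4'), which the neighbouring acetate can cap reversibly as the cis-fused dioxanylium ion 13, holding it back from loss of the C-1' proton; C-8 of 1 then attacks C-2' and the arenium ion loses its proton to give 14 and trichloroacetamide, regenerating the acid. The closest known reaction types are the Friedel–Crafts allylation of resorcinols and phloroglucinols by cyclohexenyl cations (the cannabidiol-type terpenylation) and the Lewis acid-catalysed Friedel–Crafts alkylation of arenes with trichloroacetimidates. No ring is closed: the six-membered ring is that of isophorone and the step only joins coumarin B to it. The new stereocentre C-2' is controlled by C-1': its large CH(OAc)Ar substituent sits pseudo-equatorial and the dioxanylium bridge covers the same face, so the arene enters anti and the trans (1S,2R) relationship should result. Regioselectivity in the cation is needed for the secondary terminus C-2' over the tertiary C-4', and attack at C-4' would build a quaternary carbon bearing a 2,6-disubstituted arene; site selectivity in 1 is needed for C-8 over C-6, which lies between two methoxy groups. Chemoselectivity is needed for ionisation at C-2' and not at C-α: the imidate is the only leaving group activated at −78 °C, and the acetyl group destabilises both the benzylic cation at C-α and the oxocarbenium ion that a retro-Prins fragmentation of 12 would expel.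

Step 8
Reactants: 14 (S)-(5,7-dimethoxy-2-oxo-2H-chromen-8-yl)[(1S,2R)-2-(5,7-dimethoxy-2-oxo-2H-chromen-8-yl)-4,6,6-trimethylcyclohex-3-en-1-yl]methyl acetate
Product: 15 8-[(S)-[(1S,2R)-2-(5,7-dimethoxy-2-oxo-2H-chromen-8-yl)-4,6,6-trimethylcyclohex-3-en-1-yl](hydroxy)methyl]-5,7-dimethoxy-2H-chromen-2-one
Conditions: K2CO3 (cat.), MeOH–THF, rt
Reagents that add atoms: none
Why: Carbonate-catalysed transesterification with methanol should free the hindered secondary alcohol without touching C-2'–H or the acid-labile benzylic C–O bond. Any methanolysis of a lactone reverses on mild acidification (about pH 5) during work-up, and no stereocentre is affected.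

## Compound list

1 | 5,7-dimethoxy-2H-chromen-2-one (5,7-dimethoxycoumarin) | COc1cc(OC)c2ccc(=O)oc2c1 | starting material
2 | 8-[chloro(methoxy)methyl]-5,7-dimethoxy-2H-chromen-2-one (racemic) | COC(Cl)c1c(OC)cc(OC)c2ccc(=O)oc12 | intermediate (not isolated)
3 | 5,7-dimethoxy-2-oxo-2H-chromene-8-carbaldehyde | O=Cc1c(OC)cc(OC)c2ccc(=O)oc12 | intermediate
4 | 3,5,5-trimethylcyclohex-2-en-1-one (isophorone) | CC1=CC(=O)CC(C)(C)C1 | starting material
5 | lithium 3,3,5-trimethylcyclohexa-1,5-dien-1-olate | [Li+].[O-]C1=CC(C)(C)CC(C)=C1 | intermediate (not isolated)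
6 | trimethyl[(3,3,5-trimethylcyclohexa-1,5-dien-1-yl)oxy]silane | C[Si](C)(C)OC1=CC(C)(C)CC(C)=C1 | intermediate
7 | 5,7-dimethoxy-8-[(S)-[(1S)-4,6,6-trimethyl-2-oxocyclohex-3-en-1-yl][(trimethylsilyl)oxy]methyl]-2H-chromen-2-one | COc1cc(OC)c2ccc(=O)oc2c1[C@@H](O[Si](C)(C)C)[C@H]1C(=O)C=C(C)CC1(C)C | intermediate (not isolated)
8 | 8-[(S)-hydroxy[(1S)-4,6,6-trimethyl-2-oxocyclohex-3-en-1-yl]methyl]-5,7-dimethoxy-2H-chromen-2-one | COc1cc(OC)c2ccc(=O)oc2c1[C@@H](O)[C@H]1C(=O)C=C(C)CC1(C)C | intermediate
9 | (S)-(5,7-dimethoxy-2-oxo-2H-chromen-8-yl)[(1S)-4,6,6-trimethyl-2-oxocyclohex-3-en-1-yl]methyl acetate | COc1cc(OC)c2ccc(=O)oc2c1[C@@H](OC(C)=O)[C@H]1C(=O)C=C(C)CC1(C)C | intermediate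
10 | (S)-(5,7-dimethoxy-2-oxo-2H-chromen-8-yl)[(1R,2S)-2-hydroxy-4,6,6-trimethylcyclohex-3-en-1-yl]methyl acetate | COc1cc(OC)c2ccc(=O)oc2c1[C@@H](OC(C)=O)[C@H]1[C@@H](O)C=C(C)CC1(C)C | intermediate
11 | (S)-(5,7-dimethoxy-2-oxo-2H-chromen-8-yl)[(1R,2S)-4,6,6-trimethyl-2-[(2,2,2-trichloroethanimidoyl)oxy]cyclohex-3-en-1-yl]methyl acetate | COc1cc(OC)c2ccc(=O)oc2c1[C@@H](OC(C)=O)[C@H]1[C@@H](OC(=N)C(Cl)(Cl)Cl)C=C(C)CC1(C)C | intermediate
12 | (6S)-6-[(S)-(acetyloxy)(5,7-dimethoxy-2-oxo-2H-chromen-8-yl)methyl]-3,5,5-trimethylcyclohex-2-en-1-ylium (allyl cation) | COc1cc(OC)c2ccc(=O)oc2c1[C@@H](OC(C)=O)[C@H]1[CH+]C=C(C)CC1(C)C | intermediate (not isolated)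
13 | (4S,4aR,8aS)-4-(5,7-dimethoxy-2-oxo-2H-chromen-8-yl)-2,5,5,7-tetramethyl-4a,5,6,8a-tetrahydro-4H-1,3-benzodioxin-2-ylium (cis-fused dioxanylium ion) | COc1cc(OC)c2ccc(=O)oc2c1[C@@H]([O+]=C(C)O3)[C@H]1[C@@H]3C=C(C)CC1(C)C | intermediate (not isolated)
14 | (S)-(5,7-dimethoxy-2-oxo-2H-chromen-8-yl)[(1S,2R)-2-(5,7-dimethoxy-2-oxo-2H-chromen-8-yl)-4,6,6-trimethylcyclohex-3-en-1-yl]methyl acetate | COc1cc(OC)c2ccc(=O)oc2c1[C@@H](OC(C)=O)[C@H]1[C@H](c2c(OC)cc(OC)c3ccc(=O)oc23)C=C(C)CC1(C)C | intermediate
15 | 8-[(S)-[(1S,2R)-2-(5,7-dimethoxy-2-oxo-2H-chromen-8-yl)-4,6,6-trimethylcyclohex-3-en-1-yl](hydroxy)methyl]-5,7-dimethoxy-2H-chromen-2-one (CNP0324863.2) | COc1cc(OC)c2ccc(=O)oc2c1[C@@H](O)[C@H]1[C@H](c2c(OC)cc(OC)c3ccc(=O)oc23)C=C(C)CC1(C)C | target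

## Step count and least certain steps

Total step count: 8. Longest linear sequence: 7 steps (4 to 15 through steps 2 to 8; the branch from 1 to 3 is one step).

**Step 7 (key step).** The most likely failure is loss of the C-1' proton from the cation, an elimination to a cyclohexadiene that would also erode the C-1' configuration on reprotonation. It could outrun capture because 1 is only a moderate π-nucleophile; attack at C-6 of the arene is the second risk. The fallback sets out from 11 and changes the nucleophile and the way coumarin B is made.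
- 11 is treated under the same conditions with the far more nucleophilic 3,5-dimethoxyphenol F1. This should give the ortho-C-allylated phenol (S)-(5,7-dimethoxy-2-oxo-2H-chromen-8-yl)[(1S,2R)-2-(2-hydroxy-4,6-dimethoxyphenyl)-4,6,6-trimethylcyclohex-3-en-1-yl]methyl acetate F2.
- Esterification with propiolic acid and N,N'-dicyclohexylcarbodiimide gives 2-[(1R,6S)-6-[(S)-(acetyloxy)(5,7-dimethoxy-2-oxo-2H-chromen-8-yl)methyl]-3,5,5-trimethylcyclohex-2-en-1-yl]-3,5-dimethoxyphenyl prop-2-ynoate F3.
- Gold-catalysed intramolecular hydroarylation ((Ph3P)AuNTf2, CH2Cl2, rt) closes the pyranone ring of coumarin B at its C-4–C-4a bond, the only free ortho position. The sequence comes back to the route at 14.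

**Step 3.** The most likely failure is slow addition with poor facial selectivity. The aldehyde is electron-rich and di-ortho-substituted and offers the catalyst competing Lewis-basic sites, and the nucleophilic carbon is neopentyl-like. The fallback sets out from 5 (made from 4 as in step 2) and 3 and replaces asymmetric catalysis by resolution.
- 5 is transmetalated with ClTi(OiPr)3 to tri(propan-2-yloxy)[(3,3,5-trimethylcyclohexa-1,5-dien-1-yl)oxy]titanium F4.
- Addition of F4 to 3 should be syn-selective and give 8 together with its enantiomer 8-[(R)-hydroxy[(1R)-4,6,6-trimethyl-2-oxocyclohex-3-en-1-yl]methyl]-5,7-dimethoxy-2H-chromen-2-one F5.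
- Preparative chromatography on a chiral stationary phase separates the two, and the sequence comes back to the route at 8.

**Step 1.** The most likely failure is poor site selectivity, with formylation at C-6 or at both positions. The fallback builds the coumarin after the aldehyde is in place.
- It sets out from commercial 2-hydroxy-4,6-dimethoxybenzaldehyde F6, which is esterified with propiolic acid and N,N'-dicyclohexylcarbodiimide to 2-formyl-3,5-dimethoxyphenyl prop-2-ynoate F7.
- Hydroarylation with Pd(OAc)2 in CF3CO2H–CH2Cl2 closes the pyranone ring at the C-4–C-4a bond, where only one ortho position is free. The sequence comes back to the route at 3.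

## Further compounds

F1 | step 7 | 3,5-dimethoxyphenol | COc1cc(O)cc(OC)c1
F2 | step 7 | (S)-(5,7-dimethoxy-2-oxo-2H-chromen-8-yl)[(1S,2R)-2-(2-hydroxy-4,6-dimethoxyphenyl)-4,6,6-trimethylcyclohex-3-en-1-yl]methyl acetate | COc1cc(OC)c2ccc(=O)oc2c1[C@@H](OC(C)=O)[C@H]1[C@H](c2c(OC)cc(OC)cc2O)C=C(C)CC1(C)C
F3 | step 7 | 2-[(1R,6S)-6-[(S)-(acetyloxy)(5,7-dimethoxy-2-oxo-2H-chromen-8-yl)methyl]-3,5,5-trimethylcyclohex-2-en-1-yl]-3,5-dimethoxyphenyl prop-2-ynoate | COc1cc(OC)c2ccc(=O)oc2c1[C@@H](OC(C)=O)[C@H]1[C@H](c2c(OC)cc(OC)cc2OC(=O)C#C)C=C(C)CC1(C)C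
F4 | step 3 | tri(propan-2-yloxy)[(3,3,5-trimethylcyclohexa-1,5-dien-1-yl)oxy]titanium | CC(C)O[Ti](OC(C)C)(OC(C)C)OC1=CC(C)(C)CC(C)=C1
F5 | step 3 | 8-[(R)-hydroxy[(1R)-4,6,6-trimethyl-2-oxocyclohex-3-en-1-yl]methyl]-5,7-dimethoxy-2H-chromen-2-one | COc1cc(OC)c2ccc(=O)oc2c1[C@H](O)[C@@H]1C(=O)C=C(C)CC1(C)C
F6 | step 1 | 2-hydroxy-4,6-dimethoxybenzaldehyde | COc1cc(O)c(C=O)c(OC)c1
F7 | step 1 | 2-formyl-3,5-dimethoxyphenyl prop-2-ynoate | COc1cc(OC(=O)C#C)c(C=O)c(OC)c1
A1 | alternative 1 | 5,7-dimethoxy-8-[(E)-3-methylbuta-1,3-dien-1-yl]-2H-chromen-2-one | COc1cc(OC)c2ccc(=O)oc2c1/C=C/C(C)=C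
A2 | alternative 1 | 5,7-dimethoxy-8-(3-methylbut-2-enoyl)-2H-chromen-2-one | COc1cc(OC)c2ccc(=O)oc2c1C(=O)C=C(C)C
A3 | alternative 1 | 8-[(1S,2R)-2-(5,7-dimethoxy-2-oxo-2H-chromen-8-yl)-4,6,6-trimethylcyclohex-3-ene-1-carbonyl]-5,7-dimethoxy-2H-chromen-2-one | COc1cc(OC)c2ccc(=O)oc2c1C(=O)[C@H]1[C@H](c2c(OC)cc(OC)c3ccc(=O)oc23)C=C(C)CC1(C)C
A4 | alternative 2 | 8-[(E)-2-[(2R)-6-(5,7-dimethoxy-2-oxo-2H-chromen-8-yl)-2,4,4-trimethyl-3,4-dihydro-2H-pyran-2-yl]ethenyl]-5,7-dimethoxy-2H-chromen-2-one | COc1cc(OC)c2ccc(=O)oc2c1C1=CC(C)(C)C[C@](C)(/C=C/c2c(OC)cc(OC)c3ccc(=O)oc23)O1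
A5 | alternative 2 | 8-[(1R,2R)-2-(5,7-dimethoxy-2-oxo-2H-chromen-8-yl)-4,6,6-trimethylcyclohex-3-ene-1-carbonyl]-5,7-dimethoxy-2H-chromen-2-one | COc1cc(OC)c2ccc(=O)oc2c1C(=O)[C@@H]1[C@H](c2c(OC)cc(OC)c3ccc(=O)oc23)C=C(C)CC1(C)C
A6 | alternative 3 | (2S,3E)-4-(5,7-dimethoxy-2-oxo-2H-chromen-8-yl)but-3-en-2-yl 3,3,5-trimethylhex-5-enoate | C=C(C)CC(C)(C)CC(=O)O[C@@H](C)/C=C/c1c(OC)cc(OC)c2ccc(=O)oc12
A7 | alternative 3 | (2S,3R,4E)-3-(5,7-dimethoxy-2-oxo-2H-chromen-8-yl)-2-(2,4-dimethylpent-4-en-2-yl)hex-4-enoic acid | OC(=O)[C@H](C(C)(C)CC(C)=C)[C@@H](/C=C/C)c1c(OC)cc(OC)c2ccc(=O)oc12
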